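**Plan**

1. Numbering: ring A is the fused guaiacyl ring (C1 bears C7, C2 bears C7', O4 is para to C1). Ring B is C1–C7–C8–C8'–C7'–C2, and C9/C9' are the CH2O arms on C8/C8'. Retrosynthetic cuts, in order: S–O9', C7–C8 (ring B), C8–C9, C8'–C9', C7'–C1' (pendant aryl), C2–C7'.
2. Enabling feature: C8 carries CH2OH, so C8–C9–O9 is the footprint of a reductively opened terminal oxirane with the radical at C8. C7 sits on ring A ortho to the C7' branch, so a nitrile carbon placed there lies 6-exo to that radical. Ti(III) joins these two electrophilic carbons.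
3. Forward: the C7'–C8'–C8–C9 chain is grown on a 2-bromobenzonitrile (Heck reaction, aryl 1,4-addition, formaldehyde aldol, sulfur-ylide CH2). Ring B closes last, followed by reduction, acetal formation, sulfation and hydrogenolysis.
4. Stereochemistry: C7' comes from the Rh/chiral-diene 1,4-addition and C8' from the prolinol-ether enamine catalyst. C8 comes from the chair-like ring closure and its α-carbonyl equilibration to the all-equatorial (all-trans) array.
5. Helper: the nitrile-derived oxygen on C7 ties O9 into a 1,3-dioxane, which leaves O9' as the only hydroxyl for sulfation. It is removed with the benzyl groups in the final hydrogenolysis.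

Key step: step 7

Assumption 1: sulfate monoesters are drawn and counted as free hydrogen sulfates. In practice they would be handled as salts, and the acid form released on an H+ ion-exchange resin at the end.
Assumption 2: centres that are erased later are left undefined in the SMILES because both epimers converge. These are the oxirane CH in 10, the carbinol C7 in 13–15 and the acetal CH in 14–15.

**Step 1**
Reactants: 1 4-(benzyloxy)-3-methoxybenzonitrile
Product: 2 4-(benzyloxy)-2-bromo-5-methoxybenzonitrile
Conditions: Br2, NaOAc, AcOH, rt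
Reagents that add atoms: bromine, BrBr
Why: Electrophilic aromatic bromination should go para to the methoxy group, the only unhindered activated position, as in the 6-bromination of veratraldehyde-type arenes, while NaOAc buffers HBr so that the benzyl ether survives.

**Step 2**
Reactants: 2 4-(benzyloxy)-2-bromo-5-methoxybenzonitrile; 3 acrolein diethyl acetal
Product: 5 4-(benzyloxy)-5-methoxy-2-[(E)-3-oxoprop-1-enyl]benzonitrile, via diethyl acetal 4 (not isolated)
Conditions: Pd(OAc)2 (cat.), n-Bu4NOAc, K2CO3, KCl, DMF, 90 °C; then 2 M HCl, rt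
Reagents that add atoms: water, O
Why: This is a Heck reaction with the acetal as a non-polymerising acrolein equivalent, in which the ortho nitrile speeds oxidative addition, syn β-hydride elimination gives the E-alkene, and dilute acid unmasks the enal.

**Step 3**
Reactants: 5 4-(benzyloxy)-5-methoxy-2-[(E)-3-oxoprop-1-enyl]benzonitrile; 6 [4-(benzyloxy)-3-methoxyphenyl]boronic acid
Product: 7 4-(benzyloxy)-2-{(1S)-1-[4-(benzyloxy)-3-methoxyphenyl]-3-oxopropyl}-5-methoxybenzonitrile
Conditions: [RhCl(C2H4)2]2 (cat.), (R,R)-Ph-bod* [(1R,4R)-2,5-diphenylbicyclo[2.2.2]octa-2,5-diene], KOH (cat.), MeOH–H2O 10:1, 50 °C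
Reagents that add atoms: none
Why: In this Hayashi–Miyaura asymmetric 1,4-addition the diene ligand favours 1,4- over 1,2-addition to enals, this antipode should deliver the aryl group to the Re face of C-β by the model for (E)-acceptors and so set C7' as S, and the protic medium should protonate the rhodium enolate before it can add to the nitrile.

**Step 4**
Reactants: 7 (S)-3,3-diarylpropanal
Product: 8 4-(benzyloxy)-2-{(1S,2S)-1-[4-(benzyloxy)-3-methoxyphenyl]-2-(hydroxymethyl)-3-oxopropyl}-5-methoxybenzonitrile
Conditions: aq. HCHO (37 %), (R)-α,α-diphenylprolinol TMS ether (20 mol %), pH 7 phosphate buffer, toluene, rt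
Reagents that add atoms: formaldehyde, C=O
Why: In this enamine-catalysed α-hydroxymethylation (cross-aldol with formaldehyde) the shielded E-enamine of the (R)-catalyst should set C8' under catalyst control, and the minor enantiomer of 7 becomes a separable diastereomer.

**Step 5**
Reactants: 8 β-hydroxy aldehyde
Product: 9 4-(benzyloxy)-2-{(1S,2S)-1-[4-(benzyloxy)-3-methoxyphenyl]-3-oxo-2-[(triethylsilyloxy)methyl]propyl}-5-methoxybenzonitrile
Conditions: TESCl, imidazole, CH2Cl2, 0 °C
Reagents that add atoms: chlorotriethylsilane, CC[Si](Cl)(CC)CC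
Why: Standard O-silylation under weakly basic conditions blocks hemiacetal formation, retro-aldol cleavage and dehydration of the β-hydroxy aldehyde without touching the α-centre.

**Step 6**
Reactants: 9 β-silyloxy aldehyde
Product: 10 4-(benzyloxy)-2-{(1S,2S)-1-[4-(benzyloxy)-3-methoxyphenyl]-2-(oxiran-2-yl)-3-(triethylsilyloxy)propyl}-5-methoxybenzonitrile (both oxirane epimers)
Conditions: Me3SI, n-BuLi, THF, −10 °C; then 9, −78 → 0 °C
Reagents that add atoms: trimethylsulfonium iodide, C[S+](C)C.[I-]
Why: In this Corey–Chaykovsky epoxidation the ylide adds to α-chiral β-silyloxy aldehydes faster than it enolises them and ignores the aryl nitrile, and the new oxirane centre needs no control because it becomes a planar radical in step 7.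

**Step 7**
Reactants: 10 epoxy nitrile
Product: 12 (2R,3R,4S)-6-(benzyloxy)-4-[4-(benzyloxy)-3-methoxyphenyl]-2,3-bis(hydroxymethyl)-7-methoxy-3,4-dihydronaphthalen-1(2H)-one, via ketimine 11 (not isolated)
Conditions: Cp2TiCl2 (20 mol %), Mn, 2,4,6-collidine·HCl, THF, rt, slow addition of 10; then 1 M HCl, THF, rt
Reagents that add atoms: water, O
Why: Cp2TiCl, made from Cp2TiCl2 and Mn, binds the oxirane oxygen and cleaves C8–O homolytically to the secondary β-titanoxy radical at C8, which adds to the Ti-activated nitrile carbon C7; a second Ti(III) reduces the iminyl radical, collidinium chloride protonates N–Ti and O–Ti to turn the catalyst over, and aqueous acid then hydrolyses the ketimine and the TES ether. The closest known reaction type is the titanocene(III)-mediated and -catalysed radical cyclisation of epoxy nitriles to cyclic β-hydroxy ketones, a reductive union of two electrophilic carbons. Ring B closes in the 6-exo-dig mode through the in-plane π bond of the nitrile, with C7', C2, C1 and C7 pre-organised by ring A. The C8 radical is planar, so both oxirane epimers converge; C8 is set by a chair-like transition state with CH2OTi, CH2OTES and the C7' aryl group equatorial (8,8'-trans), and because C8 ends α to C=N/C=O the acidic work-up can only drive it further to this all-equatorial isomer, while C7' and C8' are not touched. The step needs regioselective opening, secured by secondary over primary radical stability, and cyclisation ahead of capture of the radical by a second Ti(III), which would deoxygenate it to the alkene; the low stationary Ti(III) concentration of the catalytic protocol with slow addition should secure the latter. Aryl ethers and the diarylmethine C–H are inert to Ti(III).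

**Step 8**
Reactants: 12 keto diol
Product: 13 (2R,3R,4S)-6-(benzyloxy)-4-[4-(benzyloxy)-3-methoxyphenyl]-2,3-bis(hydroxymethyl)-7-methoxy-1,2,3,4-tetrahydronaphthalen-1-ol (C-1 epimers)
Conditions: NaBH4, MeOH–THF, 0 °C → rt
Reagents that add atoms: none
Why: Borohydride reduction of the aryl ketone at low temperature should outrun retro-aldol cleavage, and the new carbinol centre C7 is irrelevant because it is removed in step 11.

**Step 9**
Reactants: 13 triol
Product: 14 7,9-O-benzylidene acetal of 13 (1,3-dioxane fused to ring B at C7–C8, free 9'-OH; 7'S,8R,8'R)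
Conditions: PhCH(OMe)2, PPTS (cat.), CH2Cl2, rt
Reagents that add atoms: benzaldehyde dimethyl acetal, COC(OC)c1ccccc1
Why: Under thermodynamic transacetalisation only O7 and O9 are 1,3-related and give a six-membered 1,3-dioxane, any acetal through O9' would be seven-membered, and the weak acid should not ionise the p-alkoxybenzylic C7–O bond.

**Step 10**
Reactants: 14 acetal alcohol
Product: 15 9'-O-sulfate of 14 (hydrogen sulfate)
Conditions: SO3·pyridine, pyridine, 0 °C → rt
Reagents that add atoms: sulfur trioxide–pyridine complex, O=S(=O)([O-])[n+]1ccccc1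
Why: O-sulfation with an amine–SO3 complex takes the only free hydroxyl (O9'), and benzylidene acetals and benzyl ethers tolerate it as in carbohydrate sulfation.

**Step 11**
Reactants: 15 protected sulfate
Product: 16 [(1S,2R,3R)-7-hydroxy-1-(4-hydroxy-3-methoxyphenyl)-3-(hydroxymethyl)-6-methoxy-1,2,3,4-tetrahydronaphthalen-2-yl]methyl hydrogen sulfate (target)
Conditions: H2 (4 atm), 10 % Pd/C, MeOH–AcOH, rt; then H+ ion-exchange resin
Reagents that add atoms: none
Why: Catalytic hydrogenolysis should cleave all benzylic C–O bonds at once, namely the two aryl benzyl ethers, the benzylidene carbon and the C7–O bond (a 4-aryl-1,3-dioxane to 3-arylpropanol type cleavage), while alkyl sulfate monoesters and the three stereocentres are inert.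

**Compound list**

1 | 4-(benzyloxy)-3-methoxybenzonitrile | N#Cc1ccc(OCc2ccccc2)c(OC)c1 | starting material
2 | 4-(benzyloxy)-2-bromo-5-methoxybenzonitrile | N#Cc1cc(OC)c(OCc2ccccc2)cc1Br | intermediate
3 | acrolein diethyl acetal | C=CC(OCC)OCC | starting material
4 | 4-(benzyloxy)-2-[(E)-3,3-diethoxyprop-1-enyl]-5-methoxybenzonitrile | CCOC(OCC)/C=C/c1cc(OCc2ccccc2)c(OC)cc1C#N | intermediate
5 | 4-(benzyloxy)-5-methoxy-2-[(E)-3-oxoprop-1-enyl]benzonitrile | O=C/C=C/c1cc(OCc2ccccc2)c(OC)cc1C#N | intermediate
6 | [4-(benzyloxy)-3-methoxyphenyl]boronic acid | COc1cc(B(O)O)ccc1OCc1ccccc1 | starting material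
7 | (S)-3,3-diarylpropanal | COc1cc([C@H](CC=O)c2cc(OCc3ccccc3)c(OC)cc2C#N)ccc1OCc1ccccc1 | intermediate
8 | (1S,2S)-α-hydroxymethyl aldehyde | COc1cc([C@H]([C@H](C=O)CO)c2cc(OCc3ccccc3)c(OC)cc2C#N)ccc1OCc1ccccc1 | intermediate
9 | (1S,2S)-TES ether aldehyde | COc1cc([C@H]([C@H](C=O)CO[Si](CC)(CC)CC)c2cc(OCc3ccccc3)c(OC)cc2C#N)ccc1OCc1ccccc1 | intermediate
10 | (1S,2S)-epoxy nitrile (oxirane epimers) | COc1cc([C@H]([C@H](C2CO2)CO[Si](CC)(CC)CC)c2cc(OCc3ccccc3)c(OC)cc2C#N)ccc1OCc1ccccc1 | intermediate
11 | (2S,3R,4S)-tetralone ketimine, 9-OH, 9'-OTES | COc1cc([C@H]2c3cc(OCc4ccccc4)c(OC)cc3C(=N)[C@@H](CO)[C@@H]2CO[Si](CC)(CC)CC)ccc1OCc1ccccc1 | intermediate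
12 | (2R,3R,4S)-keto diol | COc1cc([C@H]2c3cc(OCc4ccccc4)c(OC)cc3C(=O)[C@@H](CO)[C@@H]2CO)ccc1OCc1ccccc1 | intermediate
13 | (2R,3R,4S)-triol (C-1 epimers) | COc1cc([C@H]2c3cc(OCc4ccccc4)c(OC)cc3C(O)[C@@H](CO)[C@@H]2CO)ccc1OCc1ccccc1 | intermediate
14 | 7,9-O-benzylidene acetal, free 9'-OH | COc1cc([C@H]2c3cc(OCc4ccccc4)c(OC)cc3C3OC(c4ccccc4)OC[C@H]3[C@@H]2CO)ccc1OCc1ccccc1 | intermediate
15 | 7,9-O-benzylidene acetal 9'-hydrogen sulfate | COc1cc([C@H]2c3cc(OCc4ccccc4)c(OC)cc3C3OC(c4ccccc4)OC[C@H]3[C@@H]2COS(=O)(=O)O)ccc1OCc1ccccc1 | intermediate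
16 | (7'S,8R,8'R)-isolariciresinol 9'-O-sulfate | COc1cc([C@H]2c3cc(O)c(OC)cc3C[C@@H](CO)[C@@H]2COS(=O)(=O)O)ccc1O | target

Total step count: 11. Longest linear sequence: 11 steps (from 1).

**Steps most likely to fail**

**Step 7.** The C8 radical may be captured by a second Ti(III) and lose titanium oxide (deoxygenation to the vinyl compound). It may also abstract hydrogen from the solvent before it adds to the electron-rich aryl nitrile.
- The fallback sets out from 9 and replaces the radical closure by an intramolecular nitrile oxide cycloaddition that forms the same C7–C8 bond.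
- Wittig methylenation of 9 gives the terminal alkene F1.
- DIBAL-H at −78 °C with mild acidic work-up turns the nitrile into the aryl aldehyde F2.
- Hydroxylamine gives the aldoxime F3.
- PhI(OAc)2 oxidises F3 to the nitrile oxide F4, which should add across the tethered vinyl group (C7 to C8, O to C9) to give the ring-B-fused isoxazoline F5.
- Mo(CO)6 in wet acetonitrile cleaves N–O and hydrolyses the imine to the β-hydroxy ketone TES ether F6.
- 1 M HCl removes the silyl group and equilibrates C8, and the route is rejoined at 12.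

**Step 4.** The β,β-diaryl aldehyde may form its enamine slowly, the aldol may dehydrate to the α-methylene aldehyde, and facial selectivity may be poor if catalyst and C7' are mismatched.
- The fallback sets out from 7 and uses auxiliary control with soft enolisation.
- Pinnick oxidation gives the carboxylic acid F7.
- The mixed pivalic anhydride with (R)-4-benzyl-1,3-oxazolidin-2-one and LiCl gives the N-acyl oxazolidinone F8.
- TiCl4/i-Pr2NEt and s-trioxane give the α-hydroxymethyl imide F9.
- TESCl gives the silyl ether imide F10.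
- LiBH4 releases the primary alcohol F11.
- Dess–Martin oxidation rejoins the route at 9.

**Step 11.** The hindered C7–O bond may be cleaved incompletely. Alternatively, once the ring-A phenol is free, loss of O7 through a quinone methide and its styrene tautomer may erode the C8 configuration.
- The fallback sets out from 14 and removes O7 ionically before sulfation.
- Et3SiH/BF3·OEt2 (−78 → 0 °C) should open the acetal reductively to the primary 9-O-benzyl ether and reduce the liberated p-alkoxybenzylic alcohol to CH2. This gives the 4,4',9-tri-O-benzyl isolariciresinol F12.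
- SO3·pyridine gives its 9'-hydrogen sulfate F13.
- Plain debenzylation (H2, Pd/C) rejoins the route at 16.

**Further compounds**

F1 | step 7 | terminal alkene (vinyl on C8') | COc1cc([C@H]([C@H](C=C)CO[Si](CC)(CC)CC)c2cc(OCc3ccccc3)c(OC)cc2C#N)ccc1OCc1ccccc1
F2 | step 7 | aryl aldehyde | COc1cc([C@H]([C@H](C=C)CO[Si](CC)(CC)CC)c2cc(OCc3ccccc3)c(OC)cc2C=O)ccc1OCc1ccccc1
F3 | step 7 | (E)-aldoxime | COc1cc([C@H]([C@H](C=C)CO[Si](CC)(CC)CC)c2cc(OCc3ccccc3)c(OC)cc2/C=N/O)ccc1OCc1ccccc1
F4 | step 7 | nitrile oxide | COc1cc([C@H]([C@H](C=C)CO[Si](CC)(CC)CC)c2cc(OCc3ccccc3)c(OC)cc2C#[N+][O-])ccc1OCc1ccccc1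
F5 | step 7 | ring-B-fused isoxazoline | COc1cc([C@H]2c3cc(OCc4ccccc4)c(OC)cc3C3=NOC[C@H]3[C@@H]2CO[Si](CC)(CC)CC)ccc1OCc1ccccc1
F6 | step 7 | β-hydroxy ketone TES ether | COc1cc([C@H]2c3cc(OCc4ccccc4)c(OC)cc3C(=O)[C@@H](CO)[C@@H]2CO[Si](CC)(CC)CC)ccc1OCc1ccccc1
F7 | step 4 | (S)-3,3-diarylpropanoic acid | COc1cc([C@H](CC(=O)O)c2cc(OCc3ccccc3)c(OC)cc2C#N)ccc1OCc1ccccc1
F8 | step 4 | N-acyl (R)-4-benzyloxazolidinone | COc1cc([C@H](CC(=O)N2[C@H](Cc3ccccc3)COC2=O)c2cc(OCc3ccccc3)c(OC)cc2C#N)ccc1OCc1ccccc1
F9 | step 4 | α-hydroxymethyl imide | COc1cc([C@H]([C@H](C(=O)N2[C@H](Cc3ccccc3)COC2=O)CO)c2cc(OCc3ccccc3)c(OC)cc2C#N)ccc1OCc1ccccc1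
F10 | step 4 | silyl ether imide | COc1cc([C@H]([C@H](C(=O)N2[C@H](Cc3ccccc3)COC2=O)CO[Si](CC)(CC)CC)c2cc(OCc3ccccc3)c(OC)cc2C#N)ccc1OCc1ccccc1
F11 | step 4 | primary alcohol | COc1cc([C@H]([C@H](CO)CO[Si](CC)(CC)CC)c2cc(OCc3ccccc3)c(OC)cc2C#N)ccc1OCc1ccccc1
F12 | step 11 | 4,4',9-tri-O-benzyl isolariciresinol | COc1cc([C@H]2c3cc(OCc4ccccc4)c(OC)cc3C[C@@H](COCc3ccccc3)[C@@H]2CO)ccc1OCc1ccccc1
F13 | step 11 | 4,4',9-tri-O-benzyl isolariciresinol 9'-hydrogen sulfate | COc1cc([C@H]2c3cc(OCc4ccccc4)c(OC)cc3C[C@@H](COCc3ccccc3)[C@@H]2COS(=O)(=O)O)ccc1OCc1ccccc1
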